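(The data stem from a simulated flask with constants of no real substance; noise was put on by code.)

- The pitfall I saw was to treat spent carrier as a plain catalyst, with the rate in proportion to its charge. I read this flask as a phase-transfer cycle, in which spent carrier also brings leaving group.

| flask | starting material | salt in the second phase | spent carrier | remark | volume of the second phase over the first |
|---|---|---|---|---|---|
| red | 1 M | 0.90 M | 150 mM | the very flask that is asked about, followed so far |  |
| teal | 0.50 M | 0.90 M | 150 mM | run made earlier |  |
| flask | 1.0 M | 0.900 M | 150 mM |  | 1.0 |

- red (time / min: target / %, starting material / %): 0.833: 11.5, 87.3; 1.50: 20.2, 79.6; 2.50: 30.0, 69.4; 3.00: 33.8, 64.9; 4.00: 40.8, 59.4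
- teal (time / min: target / %, starting material / %): 0.333: 5.1, 95.5; 0.667: 13.2, 91.4; 1.00: 14.6, 85.2; 2.00: 28.1, 72.7; 4.00: 46.8, 53.1

(each reading ± 1 percentage point)

* factor on the rate of making target when 20% of the starting material are converted if spent carrier is charged twice over
* factor on the rate when 20% of the starting material are converted if spent carrier is charged at 30 mM instead

- charges count per volume of the first phase; a concentration in a rate is the amount of a species over the volume of its own phase; every rate counts per litre of the first phase
- what was read earlier has a scatter of 1 percentage point, one standard deviation
- the earlier runs hold the two phases in the same ratio of volumes as the flask asked about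
- no earlier run changes the charge of spent carrier; that part of a forecast is a guess

- I worked with the fraction of starting material left, as its logarithm over time. The red flask lost 0.152 min⁻¹ up to 1.50 min, then slowed to 0.117 min⁻¹ up to 4.00 min.
- The teal flask averaged 0.158 min⁻¹ over its whole run, though it ended with less starting material left, in percent, than red. So I read the sag as following amounts, not percent conversion.
- My quantity was r, [salt in the second phase] left over the leaving group present, charged plus released. At 20% conversion in the red flask, r = 2.00.
- I took the working share of carrier to go as r/(r+b). Red's windows, at r = 3.20 and 1.33, gave a reading of b = 0.869.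
- A factor of exactly 2 on doubling needed that share unchanged. But the charge supplies 42.9% of the leaving group, so r fell to 1.40 and the share changed by a factor of 0.885.
- My reckoning gave 1.77 for doubling. At 30 mM, r = 3.04 gave 0.223. No run had varied the charge, so both were guesses in that part.
- The forecast said 1.75 and 0.22, and warned: “Carrier proportionality itself is assumed, not tested.”
- The flask gave 1.65 and 0.246.

    spent carrier + salt in the second phase ⇌ fresh carrier + spent salt in the second phase (K = 0.590, k = 9.00 L mol⁻¹ min⁻¹)
    starting material + fresh carrier → target + spent carrier (k = 2.20 L mol⁻¹ min⁻¹)
    2 fresh carrier ⇌ resting dimer, settled at all times (K = 2.10 L mol⁻¹)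

- In the red flask at 1.95 min, fresh carrier fell back 3.0 times faster than it went on to target. At 20% conversion in the red flask, where I had reckoned r = 2.00, fresh carrier held 43.1% of the catalyst.
- In a second flask with the spent carrier doubled, r at 10.0% conversion went from 3.20 to 2.00. That gave me a factor of 0.564 on the time to 20%, and the time of that flask changed by a factor of 0.631.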